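Compound numbers used throughout: **25** is the target, **21** the precursor of the key step, **24** its product, **14** the ring A ketone and **10** the ring B aldehyde. Abbreviations: geranyl = (2E)-3,7-dimethylocta-2,6-dienyl; prenyl = 3-methylbut-2-enyl; MOM = methoxymethyl; TBS = tert-butyldimethylsilyl; TES = triethylsilyl; Eu(fod)3 = tris(6,6,7,7,8,8,8-heptafluoro-2,2-dimethyloctane-3,5-dionato)europium.

## The problem

Compound 25 is a 2,3-trans flavanonol, a (2R,3R)-3,5,7-trihydroxychroman-4-one whose C2 carries a 2',4'-dihydroxyphenyl ring B. Three isoprenoid chains sit on aromatic carbon: prenyl at C8 of ring A, geranyl at C3' and prenyl at C5' of ring B. The carbon skeleton is that of a chalcone, so the pyranone ring can be closed by forming the O1–C2 bond. The real questions are the absolute configuration at C2 and C3 and the regiochemistry of three C-allylations on two electron-rich rings. Only C3 needs reagent control: it can be set as the α-carbon of a chalcone epoxide, and the benzylic C2 then follows because the ring closes to the diequatorial 2,3-trans arrangement. Every side chain lies ortho to a phenol and cyclises to a chroman in strong acid. The five trisubstituted alkenes exclude hydrogenolysis, osmylation and electrophilic epoxidation. A flavanonol with a free 7- or 4'-hydroxyl is epimerised or oxidised by base, so the end-game must be short and only mildly acidic. The structure offers its own answer to the regiochemistry: C8 is para to O5, which is held next to the C4 carbonyl, and C5' is ortho to O4', whose other ortho position C3' is blocked by geranyl. Both prenyl aryl–CH2 bonds are therefore [3,3] images of allyl ethers on O5 and O4'.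

## Retrosynthesis

**25 ⇐ 24.** The last bonds cut are oxygen–protecting-group bonds at O7, O2' and O3. Phenolic MOM ethers on O7 and O2' and a TES ether on O3 are chosen because all three should fall together in dilute methanolic acid near room temperature, where ortho-prenyl phenols persist. A MOM ether on the secondary O3 would need stronger acid, and esters would need base, so both were rejected. 24 differs from 25 only by these groups, and the forward step asks only that no chain cyclises.

**24 ⇐ 21 (key disconnection).** The two aryl–CH2 bonds, C8–CH2 on ring A and C5'–CH2 on ring B, are cut together. Direct C-prenylation of a polyphenol cannot tell C6 from C8 or C3' from C5' and competes with O-alkylation. Cross-coupling only moves the problem to a regioselective halogenation. The sigmatropic cut instead uses two oxygens that are easy to address. The C8 prenyl goes back to a prenyl ether on O5 (Claisen then Cope), and the C5' prenyl to a 1,1-dimethylallyl ether on O4' (ortho-Claisen with allyl inversion). 21 already holds the full flavanonol core and both stereocentres. The forward step must move two allyl groups from oxygen to carbon regioselectively without touching C2, C3, the geranyl chain or the acetals.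

**21 ⇐ 20 ⇐ 19.** The tertiary allyl aryl ether is the most acid-labile group of the route. It is therefore unmasked one step before use, from the sturdier 1,1-dimethylpropargyl ether of 20 by semi-hydrogenation. 20 comes from the free 3-alcohol 19 by silylation, which keeps the α-ketol away from the europium catalyst and costs nothing at the end. No skeletal bond is cut here; the gain is that the middle of the route tolerates fluoride and mild acid.

**19 ⇐ 17 (through 18).** The O1–C2 bond is cut to give the 2'-hydroxychalcone epoxide 18, carried as its silyl ether 17. An oxa-Michael/enolate hydroxylation sequence was rejected: it needs an electrophilic oxidant beside five electron-rich alkenes and passes through a flavanone enolate that ring-opens. Dihydroxylation followed by Mitsunobu closure was rejected because the osmium reagent would attack the side chains first. In the trans-epoxide both stereocentres are latent: Cα becomes C3 unchanged and Cβ becomes C2 with inversion. The forward step needs 6-endo opening at the benzylic carbon, which the 2,4-dioxygenated ring B activates under mild acid. The silyl ether lets the phenol be freed by buffered fluoride without forming a phenoxide or disturbing the MOM groups.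

**17 ⇐ 16 ⇐ 15.** Removing the epoxide oxygen gives E-enone 16, and removing the silyl group gives 2'-hydroxychalcone 15. Nucleophilic epoxidation is the one oxidation that selects the electron-poor enone over the isolated alkenes. A chiral lanthanum binaphtholate/hydroperoxide system is chosen because it runs without aqueous base and tolerates an ortho-oxygenated aroyl ring. The phenol must be capped first, since a free 2'-hydroxychalcone under basic peroxide goes on to aurones and flavonols. This step sets Cα, hence C3, hence the whole molecule.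

**15 ⇐ 14 + 10.** Cutting Cα=Cβ by a Claisen–Schmidt transform divides the molecule into ketone 14 (ring A, C4, C3) and aldehyde 10 (ring B, C2), two fragments of similar size. No other cut is as convergent, and every group in 14 and 10 is an ether, acetal or alkyne that is inert to ethanolic hydroxide.

**10 ⇐ 9 ⇐ 8 ⇐ 7 ⇐ 5 ⇐ 2 ⇐ 1 + 3.** In 10 the two oxygens must differ. In the free dihydroxy aldehyde 8 the 2-hydroxyl is chelated to the formyl group, so the 4-hydroxyl is etherified first (9) and the 2-hydroxyl protected second (10). 8 comes from bis-MOM aldehyde 7. The C3'–geranyl bond and the formyl group are installed by two directed ortho-lithiations of bis-acetal 2, made from 1. The first lithiation, between the two acetal oxygens, is alkylated with 3 to give 5; the second, ortho to one acetal, is formylated to give 7. This is longer than direct C-geranylation of a dihydroxybenzaldehyde, but every step is regiochemically unambiguous.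

**14 ⇐ 12 ⇐ 11 + 13.** Ketone 14 comes from 11 by using the reactivity order of its hydroxyls. The non-chelated 4-hydroxyl takes the acetal (12). One of the two chelated ortho hydroxyls then takes the prenyl group from 13. The last, locked in a hydrogen bond to the ketone, stays free to become O1.

## Roads not taken

**Alternative 1:** Ring A is assembled by a Danheiser benzannulation instead of being taken from the aromatic pool.
- **Cut:** three ring bonds (C8–C8a, C6–C7, C4a–C8a), leading to 3-(allyloxy)cyclobut-2-enone A2 and the prenyl-bearing siloxyalkyne A3.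
- **Forward key step:** thermolysis opens A2 to a vinylketene; [2+2] cycloaddition with A3, a second four-electron ring opening and a six-electron closure give the pentasubstituted phenol A1. In A1 the prenyl group stands at the future C8 between a free hydroxyl (future O1) and a silyl ether (future O7), with an allyl ether at the future O5.
- **Merits:** the C8 position is fixed by construction, with no C6/C8 question, and the three ring A oxygens emerge differentiated.
- **Weak points:** A2 and A3 are each multistep and sensitive, while 11 supplies the same ring ready-made. The C4a acyl group must still be introduced. The allyl ether must later be removed with zerovalent palladium beside prenyl groups. Ring B is not addressed at all.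
- **Comparison:** for regiochemical certainty on ring A this road is better. The chosen plan sets against it a two-step ring A ketone 14, a para-selective migration of a well-studied type, and one operation (step 15) that serves both rings.

**Alternative 2:** Ring B is built by Diels–Alder reaction and aromatisation.
- **Cut:** C1'–C2' and C5'–C6', leading to the 2-geranyl-4-prenyl-1-methoxy-1,3-bis(trimethylsilyloxy)diene A5 and methyl propiolate A6.
- **Forward key step:** [4+2] cycloaddition, with the nucleophilic diene terminus bonding to the β-carbon of A6, then elimination and desilylation, gives benzoate A4 with both hydroxyls and both chains of ring B in place.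
- **Merits:** both chains are placed unambiguously, there is no ortho/ortho' choice, and the geranyl chain is never heated beside a migrating allyl group.
- **Weak points:** A5 is tetrasubstituted, hindered and hydrolytically labile, and its 4-substituent must be cis to reach the reactive conformation. A4 is an ester that needs redox adjustment to the aldehyde and phenol protection. The ring A prenyl remains unsolved and would still call for the O5-to-C8 migration.
- **Comparison:** for ring B alone this road is at least as good in regiochemical certainty and similar in length. The chosen plan sets against it cheap aromatic starting materials (1, 11), no moisture-sensitive diene, and one reaction type for both prenyl groups.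

**Alternative 3:** Ring A is closed last by a polyketide-like Claisen condensation.
- **Cut:** C4a–C5. The precursor is the 2,3-dihydro-4H-pyran-4-one A8, which carries both stereocentres, the complete ring B and a prenylated β-keto ester chain on the future C8a.
- **Forward key step:** base forms the vinylogous enolate, its α-carbon (future C4a) attacks the ester carbonyl, and enolisation of the triketone gives flavanonol A7 with free 5- and 7-hydroxyls.
- **Merits:** the prenyl group is fixed at C8 by its place in the chain, and no sigmatropic step is needed.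
- **Weak points:** both stereocentres must survive a strongly basic step inside a vinylogous ester. C3–H is α to the ketone, and the dienolate can expel O1 from C2, so epimerisation or ring opening threatens the most valuable intermediate. A8 needs a long enantioselective synthesis, and ring B with both chains must be made beforehand by other means.
- **Comparison:** A7 is as close to 25 as 24 is, and this road avoids any C6/C8 question. The chosen plan sets against it stereocentres made late from a simple chalcone that never meet strong base, and a much shorter sequence.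

Key step: step 15

Assumption: the sense of induction of the lanthanum–binaphtholate epoxidation is taken to be that known for simple chalcones, the (S)-ligand giving the (αR,βS)-epoxide; if it is opposite on this substrate the enantiomeric ligand is used and nothing else changes.

## Route

Step 1
Reactants: 1 resorcinol
Product: 2 1,3-bis(methoxymethoxy)benzene
Conditions: MOMCl, i-Pr2NEt, CH2Cl2, 0 °C to rt
Reagents that add atoms: chloromethyl methyl ether, COCCl
Why: O-alkylation of both phenols with the chloromethyl ether (acetal protection); the substrate is symmetric, so there is no selectivity issue.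

Step 2
Reactants: 2 1,3-bis(methoxymethoxy)benzene; 3 geranyl bromide
Product: 5 2-geranyl-1,3-bis(methoxymethoxy)benzene, via 2-lithio-1,3-bis(methoxymethoxy)benzene 4 (not isolated)
Conditions: n-BuLi, THF, 0 °C to rt; then 3, 0 °C to rt
Reagents that add atoms: none
Why: Directed ortho-lithiation at the doubly coordinated position between the two acetal oxygens, then SN2 alkylation of aryllithium 4 at the unhindered primary allylic carbon of 3, which keeps the E-alkene.

Step 3
Reactants: 5 2-geranyl-1,3-bis(methoxymethoxy)benzene
Product: 7 3-geranyl-2,4-bis(methoxymethoxy)benzaldehyde, via 3-geranyl-2,4-bis(methoxymethoxy)phenyllithium 6 (not isolated)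
Conditions: n-BuLi, TMEDA, THF, 0 °C; then DMF; H2O
Reagents that add atoms: N,N-dimethylformamide, CN(C)C=O
Why: Second directed ortho-lithiation at the only ring position type still ortho to an acetal oxygen (C4 and C6 are equivalent), followed by formylation of 6 with the formamide.

Step 4
Reactants: 7 3-geranyl-2,4-bis(methoxymethoxy)benzaldehyde
Product: 8 3-geranyl-2,4-dihydroxybenzaldehyde
Conditions: 3 M aq. HCl, MeOH, rt
Reagents that add atoms: none
Why: Acid-catalysed methanolysis of aryl MOM acetals; in dilute acid at room temperature the geranyl chain should not cyclise onto the new phenols.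

Step 5
Reactants: 8 3-geranyl-2,4-dihydroxybenzaldehyde
Product: 9 3-geranyl-2-hydroxy-4-(2-methylbut-3-yn-2-yloxy)benzaldehyde
Conditions: 3-chloro-3-methylbut-1-yne, K2CO3, KI, CuI (cat.), acetone, 55 °C
Reagents that add atoms: 3-chloro-3-methylbut-1-yne, CC(C)(Cl)C#C
Why: Selective etherification of the free and more acidic 4-hydroxyl, the 2-hydroxyl being held in a hydrogen bond to the formyl group; copper-assisted substitution of the tertiary propargylic chloride tolerates the hindered phenol.

Step 6
Reactants: 9 3-geranyl-2-hydroxy-4-(2-methylbut-3-yn-2-yloxy)benzaldehyde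
Product: 10 3-geranyl-2-(methoxymethoxy)-4-(2-methylbut-3-yn-2-yloxy)benzaldehyde
Conditions: NaH, MOMCl, DMF, 0 °C
Reagents that add atoms: chloromethyl methyl ether, COCCl
Why: MOM protection of the chelated phenol as its sodium salt; this blocks O2' of ring B during ring closure and lasts to the final step.

Step 7
Reactants: 11 2',4',6'-trihydroxyacetophenone
Product: 12 1-[2,6-dihydroxy-4-(methoxymethoxy)phenyl]ethanone
Conditions: MOMCl (1 equiv), i-Pr2NEt, CH2Cl2, 0 °C
Reagents that add atoms: chloromethyl methyl ether, COCCl
Why: Selective acetal protection; the 4-hydroxyl is the only non-chelated and the most acidic hydroxyl, so one equivalent of reagent should react there first.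

Step 8
Reactants: 12 1-[2,6-dihydroxy-4-(methoxymethoxy)phenyl]ethanone; 13 prenyl bromide
Product: 14 1-[2-hydroxy-4-(methoxymethoxy)-6-(3-methylbut-2-enyloxy)phenyl]ethanone
Conditions: K2CO3, acetone, rt to 40 °C
Reagents that add atoms: none
Why: Williamson mono-O-alkylation of one of two equivalent chelated phenols; the remaining hydroxyl is then locked in a strong hydrogen bond to the ketone and should not react further.

Step 9
Reactants: 14 1-[2-hydroxy-4-(methoxymethoxy)-6-(3-methylbut-2-enyloxy)phenyl]ethanone; 10 3-geranyl-2-(methoxymethoxy)-4-(2-methylbut-3-yn-2-yloxy)benzaldehyde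
Product: 15 (E)-3-[3-geranyl-2-(methoxymethoxy)-4-(2-methylbut-3-yn-2-yloxy)phenyl]-1-[2-hydroxy-4-(methoxymethoxy)-6-(3-methylbut-2-enyloxy)phenyl]prop-2-en-1-one
Conditions: KOH, EtOH, rt
Reagents that add atoms: none
Why: Claisen–Schmidt condensation (aldol addition, then E1cB dehydration) to the thermodynamically favoured E-enone; ethers, acetals and the alkyne are inert to ethanolic hydroxide.

Step 10
Reactants: 15 the 2'-hydroxychalcone of step 9
Product: 16 (E)-1-[2-(tert-butyldimethylsilyloxy)-4-(methoxymethoxy)-6-(3-methylbut-2-enyloxy)phenyl]-3-[3-geranyl-2-(methoxymethoxy)-4-(2-methylbut-3-yn-2-yloxy)phenyl]prop-2-en-1-one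
Conditions: TBSCl, imidazole, DMAP (cat.), DMF, rt to 40 °C
Reagents that add atoms: tert-butyldimethylsilyl chloride, CC(C)(C)[Si](C)(C)Cl
Why: Silylation of the chelated phenol; the silyl ether prevents Algar–Flynn–Oyamada chemistry in the next step and is a fluoride-labile trigger orthogonal to the MOM groups.

Step 11
Reactants: 16 the 2'-silyloxychalcone of step 10
Product: 17 [2-(tert-butyldimethylsilyloxy)-4-(methoxymethoxy)-6-(3-methylbut-2-enyloxy)phenyl]{(2R,3S)-3-[3-geranyl-2-(methoxymethoxy)-4-(2-methylbut-3-yn-2-yloxy)phenyl]oxiran-2-yl}methanone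
Conditions: La(O-iPr)3 (10 mol%), (S)-BINOL (10 mol%), Ph3As=O (10 mol%), TBHP (decane), MS 4 Å, THF, rt
Reagents that add atoms: tert-butyl hydroperoxide, CC(C)(C)OO
Why: Catalytic asymmetric nucleophilic (Weitz–Scheffer-type) epoxidation; the lanthanum-bound peroxide adds only to the enone β-carbon, leaving the isolated alkenes and the alkyne untouched. The chiral binaphtholate complex selects the enone face, and the (S)-ligand is expected to give the trans-(αR,βS) epoxide, which fixes the future C3.

Step 12
Reactants: 17 the (2R,3S)-epoxy ketone of step 11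
Product: 19 (2R,3R)-2-[3-geranyl-2-(methoxymethoxy)-4-(2-methylbut-3-yn-2-yloxy)phenyl]-3-hydroxy-7-(methoxymethoxy)-5-(3-methylbut-2-enyloxy)chroman-4-one, via 2'-hydroxychalcone epoxide 18 (not isolated)
Conditions: TBAF, AcOH, THF, 0 °C; then PPTS (cat.), 0 °C to rt
Reagents that add atoms: none
Why: Buffered fluoride frees phenol 18 without forming a phenoxide; mild acid then induces 6-endo epoxide opening at the benzylic carbon, activated by the ortho and para oxygens of ring B, with inversion to give the 2,3-trans (2R,3R) ring. C3 is untouched, and even if the opening has cationic character the diequatorial trans product should prevail.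

Step 13
Reactants: 19 the (2R,3R)-flavanonol of step 12
Product: 20 (2R,3R)-2-[3-geranyl-2-(methoxymethoxy)-4-(2-methylbut-3-yn-2-yloxy)phenyl]-7-(methoxymethoxy)-5-(3-methylbut-2-enyloxy)-3-(triethylsilyloxy)chroman-4-one
Conditions: TESCl, imidazole, DMF, 0 °C to rt
Reagents that add atoms: chlorotriethylsilane, CC[Si](Cl)(CC)CC
Why: Silylation of the secondary α-hydroxy ketone under near-neutral conditions; the ether keeps the α-ketol from binding the europium catalyst and falls with the MOM groups in the last step.

Step 14
Reactants: 20 the 3-O-triethylsilyl propargyl ether of step 13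
Product: 21 (2R,3R)-2-[3-geranyl-2-(methoxymethoxy)-4-(2-methylbut-3-en-2-yloxy)phenyl]-7-(methoxymethoxy)-5-(3-methylbut-2-enyloxy)-3-(triethylsilyloxy)chroman-4-one
Conditions: H2 (1 atm), Pd/CaCO3 poisoned with Pb(OAc)2 (Lindlar catalyst), quinoline, EtOAc, rt
Reagents that add atoms: none
Why: Lindlar semi-hydrogenation of the terminal alkyne to the vinyl group; the poisoned catalyst should leave the trisubstituted alkenes, the prenyl aryl ether and the ketone alone.

Step 15
Reactants: 21 the bis(allyl ether) of step 14
Product: 24 (2R,3R)-2-[3-geranyl-4-hydroxy-2-(methoxymethoxy)-5-(3-methylbut-2-enyl)phenyl]-5-hydroxy-7-(methoxymethoxy)-8-(3-methylbut-2-enyl)-3-(triethylsilyloxy)chroman-4-one, via C6 dienone 22 (not isolated), via mono-rearranged ether 23 (not isolated)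
Conditions: Eu(fod)3 (15 mol%), NaHCO3, PhCl, 85 °C; then 125 °C
Reagents that add atoms: none
Why: Two independent [3,3] cascades of known type run in one flask: the Eu(fod)3-catalysed para-Claisen–Cope rearrangement of a 5-O-prenyl flavonoid and the thermal ortho-Claisen rearrangement of an aryl 1,1-dimethylallyl ether. Trivalent europium binds the C4 carbonyl and O5 and lowers the barrier of the Claisen shift of the prenyl ether to C6, giving dienone 22 with an inverted 1,1-dimethylallyl group; a Cope shift carries that group to C8 as a normal prenyl group, and enolisation restores ring A as the chelated 5-phenol of 23. Raising the temperature brings on the uncatalysed Claisen shift of the tertiary ether on ring B; only C5' carries hydrogen, so only there can the dienone enolise, and allyl inversion delivers a normal prenyl group at C5'. No ring is closed, and the sp3 centres at C6, C8 and C5' are transient and vanish on enolisation, so no stereocentre is created. On ring A the step needs C8 over C6, which is secured by the Cope step relieving the crowded C6 dienone beside the 7-O-MOM group and by europium chelation keeping the temperature below that of the unselective thermal reaction. On ring B it needs C5' over C3', which is secured by the geranyl block, since a shift to C3' is reversible and unproductive. C2 and C3 take no part: the medium is neutral and buffered, O3 is silylated and O2' is an acetal, so neither enolisation towards C3 nor opening of the O1–C2 bond is expected. The geranyl E-alkene is not at risk because that chain is in no productive shift.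

Step 16
Reactants: 24 the doubly rearranged flavanonol of step 15
Product: 25 (2R,3R)-2-[3-geranyl-2,4-dihydroxy-5-(3-methylbut-2-enyl)phenyl]-3,5,7-trihydroxy-8-(3-methylbut-2-enyl)chroman-4-one
Conditions: 3 M aq. HCl, MeOH, rt to 40 °C
Reagents that add atoms: none
Why: Acid-catalysed methanolysis of the two phenolic MOM acetals and the TES ether in one operation; the acid is dilute and the temperature low so that the chains should not cyclise onto the phenols and C2 and C3 should not be disturbed.

## Compound list

1 | resorcinol (benzene-1,3-diol) | Oc1cccc(O)c1 | starting material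
2 | 1,3-bis(methoxymethoxy)benzene | COCOc1cccc(OCOC)c1 | intermediate
3 | geranyl bromide, (2E)-1-bromo-3,7-dimethylocta-2,6-diene | CC(C)=CCC/C(C)=C/CBr | starting material
4 | 2-lithio-1,3-bis(methoxymethoxy)benzene | [Li]c1c(OCOC)cccc1OCOC | intermediate
5 | 2-geranyl-1,3-bis(methoxymethoxy)benzene | CC(C)=CCC/C(C)=C/Cc1c(OCOC)cccc1OCOC | intermediate
6 | 3-geranyl-2,4-bis(methoxymethoxy)phenyllithium | CC(C)=CCC/C(C)=C/Cc1c(OCOC)ccc([Li])c1OCOC | intermediate
7 | 3-geranyl-2,4-bis(methoxymethoxy)benzaldehyde | CC(C)=CCC/C(C)=C/Cc1c(OCOC)ccc(C=O)c1OCOC | intermediate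
8 | 3-geranyl-2,4-dihydroxybenzaldehyde | CC(C)=CCC/C(C)=C/Cc1c(O)ccc(C=O)c1O | intermediate
9 | 3-geranyl-2-hydroxy-4-(2-methylbut-3-yn-2-yloxy)benzaldehyde | CC(C)=CCC/C(C)=C/Cc1c(OC(C)(C)C#C)ccc(C=O)c1O | intermediate
10 | 3-geranyl-2-(methoxymethoxy)-4-(2-methylbut-3-yn-2-yloxy)benzaldehyde | CC(C)=CCC/C(C)=C/Cc1c(OC(C)(C)C#C)ccc(C=O)c1OCOC | intermediate
11 | 2',4',6'-trihydroxyacetophenone | CC(=O)c1c(O)cc(O)cc1O | starting material
12 | 1-[2,6-dihydroxy-4-(methoxymethoxy)phenyl]ethanone | CC(=O)c1c(O)cc(OCOC)cc1O | intermediate
13 | prenyl bromide, 1-bromo-3-methylbut-2-ene | CC(C)=CCBr | starting material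
14 | 1-[2-hydroxy-4-(methoxymethoxy)-6-(3-methylbut-2-enyloxy)phenyl]ethanone | CC(=O)c1c(O)cc(OCOC)cc1OCC=C(C)C | intermediate
15 | (E)-3-[3-geranyl-2-(methoxymethoxy)-4-(2-methylbut-3-yn-2-yloxy)phenyl]-1-[2-hydroxy-4-(methoxymethoxy)-6-(3-methylbut-2-enyloxy)phenyl]prop-2-en-1-one | CC(C)=CCC/C(C)=C/Cc1c(OC(C)(C)C#C)ccc(/C=C/C(=O)c2c(O)cc(OCOC)cc2OCC=C(C)C)c1OCOC | intermediate
16 | 2'-O-tert-butyldimethylsilyl ether of 15 | CC(C)=CCC/C(C)=C/Cc1c(OC(C)(C)C#C)ccc(/C=C/C(=O)c2c(O[Si](C)(C)C(C)(C)C)cc(OCOC)cc2OCC=C(C)C)c1OCOC | intermediate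
17 | [2-(tert-butyldimethylsilyloxy)-4-(methoxymethoxy)-6-(3-methylbut-2-enyloxy)phenyl]{(2R,3S)-3-[3-geranyl-2-(methoxymethoxy)-4-(2-methylbut-3-yn-2-yloxy)phenyl]oxiran-2-yl}methanone | CC(C)=CCC/C(C)=C/Cc1c(OC(C)(C)C#C)ccc([C@@H]2O[C@H]2C(=O)c3c(O[Si](C)(C)C(C)(C)C)cc(OCOC)cc3OCC=C(C)C)c1OCOC | intermediate
18 | {(2R,3S)-3-[3-geranyl-2-(methoxymethoxy)-4-(2-methylbut-3-yn-2-yloxy)phenyl]oxiran-2-yl}[2-hydroxy-4-(methoxymethoxy)-6-(3-methylbut-2-enyloxy)phenyl]methanone | CC(C)=CCC/C(C)=C/Cc1c(OC(C)(C)C#C)ccc([C@@H]2O[C@H]2C(=O)c3c(O)cc(OCOC)cc3OCC=C(C)C)c1OCOC | intermediate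
19 | (2R,3R)-2-[3-geranyl-2-(methoxymethoxy)-4-(2-methylbut-3-yn-2-yloxy)phenyl]-3-hydroxy-7-(methoxymethoxy)-5-(3-methylbut-2-enyloxy)chroman-4-one | CC(C)=CCC/C(C)=C/Cc1c(OC(C)(C)C#C)ccc([C@H]2Oc3cc(OCOC)cc(OCC=C(C)C)c3C(=O)[C@@H]2O)c1OCOC | intermediate
20 | (2R,3R)-2-[3-geranyl-2-(methoxymethoxy)-4-(2-methylbut-3-yn-2-yloxy)phenyl]-7-(methoxymethoxy)-5-(3-methylbut-2-enyloxy)-3-(triethylsilyloxy)chroman-4-one | CC(C)=CCC/C(C)=C/Cc1c(OC(C)(C)C#C)ccc([C@H]2Oc3cc(OCOC)cc(OCC=C(C)C)c3C(=O)[C@@H]2O[Si](CC)(CC)CC)c1OCOC | intermediate
21 | (2R,3R)-2-[3-geranyl-2-(methoxymethoxy)-4-(2-methylbut-3-en-2-yloxy)phenyl]-7-(methoxymethoxy)-5-(3-methylbut-2-enyloxy)-3-(triethylsilyloxy)chroman-4-one | CC(C)=CCC/C(C)=C/Cc1c(OC(C)(C)C=C)ccc([C@H]2Oc3cc(OCOC)cc(OCC=C(C)C)c3C(=O)[C@@H]2O[Si](CC)(CC)CC)c1OCOC | intermediate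
22 | (2R,3R)-2-[3-geranyl-2-(methoxymethoxy)-4-(2-methylbut-3-en-2-yloxy)phenyl]-7-(methoxymethoxy)-6-(2-methylbut-3-en-2-yl)-3-(triethylsilyloxy)-2,3-dihydrochromene-4,5(6H)-dione, C6 epimers | CC(C)=CCC/C(C)=C/Cc1c(OC(C)(C)C=C)ccc([C@H]2OC=3C=C(OCOC)C(C(C)(C)C=C)C(=O)C=3C(=O)[C@@H]2O[Si](CC)(CC)CC)c1OCOC | intermediate
23 | (2R,3R)-2-[3-geranyl-2-(methoxymethoxy)-4-(2-methylbut-3-en-2-yloxy)phenyl]-5-hydroxy-7-(methoxymethoxy)-8-(3-methylbut-2-enyl)-3-(triethylsilyloxy)chroman-4-one | CC(C)=CCC/C(C)=C/Cc1c(OC(C)(C)C=C)ccc([C@H]2Oc3c(CC=C(C)C)c(OCOC)cc(O)c3C(=O)[C@@H]2O[Si](CC)(CC)CC)c1OCOC | intermediate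
24 | (2R,3R)-2-[3-geranyl-4-hydroxy-2-(methoxymethoxy)-5-(3-methylbut-2-enyl)phenyl]-5-hydroxy-7-(methoxymethoxy)-8-(3-methylbut-2-enyl)-3-(triethylsilyloxy)chroman-4-one | CC(C)=CCC/C(C)=C/Cc1c(O)c(CC=C(C)C)cc([C@H]2Oc3c(CC=C(C)C)c(OCOC)cc(O)c3C(=O)[C@@H]2O[Si](CC)(CC)CC)c1OCOC | intermediate
25 | (2R,3R)-2-[3-geranyl-2,4-dihydroxy-5-(3-methylbut-2-enyl)phenyl]-3,5,7-trihydroxy-8-(3-methylbut-2-enyl)chroman-4-one | CC(C)=CCC/C(C)=C/Cc1c(O)c(CC=C(C)C)cc([C@H]2Oc3c(CC=C(C)C)c(O)cc(O)c3C(=O)[C@@H]2O)c1O | target

## Step count and risk

Total step count: 16. Longest linear sequence: 14 steps (steps 1–6 and 9–16, from 1).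

**Step 15 (key step).**
- What may go wrong: the tertiary allyl ether on O4' may ionise or eliminate under the Lewis acid before it rearranges. On ring A the C6 dienone may enolise faster than it undergoes the Cope shift, so that the inverted allyl group stays at C6. A reversible shift to the blocked C3' may open a path for migration of the geranyl group. Long heating after the 4'-hydroxyl is freed may allow epimerisation at C2 by opening of the O1–C2 bond.
- Fallback (from 10, back at 25): the two migrations are separated, and the ring B shift is moved to the aldehyde stage, where it is a plain thermal ortho-Claisen rearrangement of a small, robust molecule. Semi-hydrogenation of 10 (H2, Pd/CaCO3 poisoned with Pb(OAc)2, quinoline) gives 3-geranyl-2-(methoxymethoxy)-4-(2-methylbut-3-en-2-yloxy)benzaldehyde F1. Heating (DMF, 120 °C) gives 3-geranyl-4-hydroxy-2-(methoxymethoxy)-5-prenylbenzaldehyde F2, and NaH/MOMCl gives 3-geranyl-2,4-bis(methoxymethoxy)-5-prenylbenzaldehyde F3. F3 then replaces 10. Claisen–Schmidt condensation with 14 gives the 2'-hydroxychalcone F4 and silylation its TBS ether F5. The same asymmetric epoxidation gives the (2R,3S)-epoxy ketone F6, and desilylative ring closure the (2R,3R)-flavanonol F7. Silylation gives the 3-O-triethylsilyl ether F8. Only the europium-catalysed O5-to-C8 shift then remains (Eu(fod)3, NaHCO3, PhCl, 85 °C), giving the 5-hydroxy-8-prenyl flavanonol F9. Methanolic HCl removes three MOM groups and the silyl ether to reach 25.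

**Step 12.**
- What may go wrong: the freed phenol may attack Cα in a 5-exo mode. The activated benzylic epoxide may rearrange by a 1,2-aroyl shift (Meinwald type) or be opened by acetate or fluoride before the phenol reaches it. Ionisation at Cβ may erode the trans selectivity.
- Fallback (from 17, back at 19): the C–O bond at Cβ is broken first with a soft external nucleophile and O1–C2 is formed afterwards by thiophilic activation, so the ring size is fixed at six. Benzyl mercaptan with SnCl4 in CH2Cl2 at −20 °C opens 17 at the benzylic carbon to the β-benzylsulfanyl α-hydroxy ketone F10 (Cα unchanged, Cβ a mixture). TBAF/AcOH frees the phenol F11. AgBF4 in CH2Cl2 at 0 °C then closes the ring through the benzylic cation to the trans-flavanonol 19.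

**Step 11.**
- What may go wrong: enantiofacial discrimination or turnover may be poor because the 2',6'-disubstituted aroyl group is twisted out of the enone plane and the β-aryl group is very electron-rich. The lanthanum alkoxide may also partly cleave the aryl silyl ether.
- Fallback (from 16, back at 19): reagent control is given up. Achiral Weitz–Scheffer epoxidation (TBHP, DBU, PhMe, rt) gives the racemic trans-epoxy ketone F12. The conditions of step 12 give the racemic trans-flavanonol F13. F13 is resolved by preparative chromatography on a cellulose tris(3,5-dimethylphenylcarbamate) stationary phase, and the (2R,3R)-enantiomer is 19.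

**Step 16.**
- What may go wrong: a prenyl or geranyl chain may cyclise onto its neighbouring phenol before the hindered 2'-O-MOM group has gone. Acid may also ionise the O1–C2 bond, which is activated by the 2'- and 4'-oxygens, and cause epimerisation.
- Fallback (from 24, back at 25): the groups are removed one after the other under aprotic conditions. HF·pyridine buffered with pyridine (THF, 0 °C) removes the silyl ether to give the 3-hydroxy bis-MOM ether F14. ZnBr2 with propane-1-thiol (CH2Cl2, 0 °C, short contact) then transfers both MOM groups to sulfur and gives 25.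

## Further compounds

F1 | step 15 | 3-geranyl-2-(methoxymethoxy)-4-(2-methylbut-3-en-2-yloxy)benzaldehyde | CC(C)=CCC/C(C)=C/Cc1c(OC(C)(C)C=C)ccc(C=O)c1OCOC
F2 | step 15 | 3-geranyl-4-hydroxy-2-(methoxymethoxy)-5-(3-methylbut-2-enyl)benzaldehyde | CC(C)=CCC/C(C)=C/Cc1c(O)c(CC=C(C)C)cc(C=O)c1OCOC
F3 | step 15 | 3-geranyl-2,4-bis(methoxymethoxy)-5-(3-methylbut-2-enyl)benzaldehyde | CC(C)=CCC/C(C)=C/Cc1c(OCOC)c(CC=C(C)C)cc(C=O)c1OCOC
F4 | step 15 | (E)-3-[3-geranyl-2,4-bis(methoxymethoxy)-5-(3-methylbut-2-enyl)phenyl]-1-[2-hydroxy-4-(methoxymethoxy)-6-(3-methylbut-2-enyloxy)phenyl]prop-2-en-1-one | CC(C)=CCC/C(C)=C/Cc1c(OCOC)c(CC=C(C)C)cc(/C=C/C(=O)c2c(O)cc(OCOC)cc2OCC=C(C)C)c1OCOC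
F5 | step 15 | 2'-O-tert-butyldimethylsilyl ether of F4 | CC(C)=CCC/C(C)=C/Cc1c(OCOC)c(CC=C(C)C)cc(/C=C/C(=O)c2c(O[Si](C)(C)C(C)(C)C)cc(OCOC)cc2OCC=C(C)C)c1OCOC
F6 | step 15 | [2-(tert-butyldimethylsilyloxy)-4-(methoxymethoxy)-6-(3-methylbut-2-enyloxy)phenyl]{(2R,3S)-3-[3-geranyl-2,4-bis(methoxymethoxy)-5-(3-methylbut-2-enyl)phenyl]oxiran-2-yl}methanone | CC(C)=CCC/C(C)=C/Cc1c(OCOC)c(CC=C(C)C)cc([C@@H]2O[C@H]2C(=O)c3c(O[Si](C)(C)C(C)(C)C)cc(OCOC)cc3OCC=C(C)C)c1OCOC
F7 | step 15 | (2R,3R)-2-[3-geranyl-2,4-bis(methoxymethoxy)-5-(3-methylbut-2-enyl)phenyl]-3-hydroxy-7-(methoxymethoxy)-5-(3-methylbut-2-enyloxy)chroman-4-one | CC(C)=CCC/C(C)=C/Cc1c(OCOC)c(CC=C(C)C)cc([C@H]2Oc3cc(OCOC)cc(OCC=C(C)C)c3C(=O)[C@@H]2O)c1OCOC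
F8 | step 15 | 3-O-triethylsilyl ether of F7 | CC(C)=CCC/C(C)=C/Cc1c(OCOC)c(CC=C(C)C)cc([C@H]2Oc3cc(OCOC)cc(OCC=C(C)C)c3C(=O)[C@@H]2O[Si](CC)(CC)CC)c1OCOC
F9 | step 15 | (2R,3R)-2-[3-geranyl-2,4-bis(methoxymethoxy)-5-(3-methylbut-2-enyl)phenyl]-5-hydroxy-7-(methoxymethoxy)-8-(3-methylbut-2-enyl)-3-(triethylsilyloxy)chroman-4-one | CC(C)=CCC/C(C)=C/Cc1c(OCOC)c(CC=C(C)C)cc([C@H]2Oc3c(CC=C(C)C)c(OCOC)cc(O)c3C(=O)[C@@H]2O[Si](CC)(CC)CC)c1OCOC
F10 | step 12 | (2S)-3-(benzylsulfanyl)-1-[2-(tert-butyldimethylsilyloxy)-4-(methoxymethoxy)-6-(3-methylbut-2-enyloxy)phenyl]-3-[3-geranyl-2-(methoxymethoxy)-4-(2-methylbut-3-yn-2-yloxy)phenyl]-2-hydroxypropan-1-one, C3 epimers | CC(C)=CCC/C(C)=C/Cc1c(OC(C)(C)C#C)ccc(C(SCc2ccccc2)[C@@H](O)C(=O)c3c(O[Si](C)(C)C(C)(C)C)cc(OCOC)cc3OCC=C(C)C)c1OCOC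
F11 | step 12 | (2S)-3-(benzylsulfanyl)-3-[3-geranyl-2-(methoxymethoxy)-4-(2-methylbut-3-yn-2-yloxy)phenyl]-2-hydroxy-1-[2-hydroxy-4-(methoxymethoxy)-6-(3-methylbut-2-enyloxy)phenyl]propan-1-one, C3 epimers | CC(C)=CCC/C(C)=C/Cc1c(OC(C)(C)C#C)ccc(C(SCc2ccccc2)[C@@H](O)C(=O)c3c(O)cc(OCOC)cc3OCC=C(C)C)c1OCOC
F12 | step 11 | racemic trans-epoxy ketone of the constitution of 17 (drawn without stereocentre descriptors) | CC(C)=CCC/C(C)=C/Cc1c(OC(C)(C)C#C)ccc(C2OC2C(=O)c3c(O[Si](C)(C)C(C)(C)C)cc(OCOC)cc3OCC=C(C)C)c1OCOC
F13 | step 11 | racemic 2,3-trans-flavanonol of the constitution of 19 (drawn without stereocentre descriptors) | CC(C)=CCC/C(C)=C/Cc1c(OC(C)(C)C#C)ccc(C2Oc3cc(OCOC)cc(OCC=C(C)C)c3C(=O)C2O)c1OCOC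
F14 | step 16 | (2R,3R)-2-[3-geranyl-4-hydroxy-2-(methoxymethoxy)-5-(3-methylbut-2-enyl)phenyl]-3,5-dihydroxy-7-(methoxymethoxy)-8-(3-methylbut-2-enyl)chroman-4-one | CC(C)=CCC/C(C)=C/Cc1c(O)c(CC=C(C)C)cc([C@H]2Oc3c(CC=C(C)C)c(OCOC)cc(O)c3C(=O)[C@@H]2O)c1OCOC
A1 | alternative 1 | 5-(allyloxy)-2-(3-methylbut-2-enyl)-3-(triisopropylsilyloxy)phenol | Oc1cc(OCC=C)cc(O[Si](C(C)C)(C(C)C)C(C)C)c1CC=C(C)C
A2 | alternative 1 | 3-(allyloxy)cyclobut-2-en-1-one | O=C1C=C(OCC=C)C1
A3 | alternative 1 | triisopropyl[(5-methylhex-4-en-1-yn-1-yl)oxy]silane | CC(C)=CCC#CO[Si](C(C)C)(C(C)C)C(C)C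
A4 | alternative 2 | methyl 3-geranyl-2,4-dihydroxy-5-(3-methylbut-2-enyl)benzoate | CC(C)=CCC/C(C)=C/Cc1c(O)c(CC=C(C)C)cc(C(=O)OC)c1O
A5 | alternative 2 | 2-geranyl-1-methoxy-4-(3-methylbut-2-enyl)-1,3-bis(trimethylsilyloxy)buta-1,3-diene | COC(O[Si](C)(C)C)=C(C/C=C(\C)CCC=C(C)C)C(O[Si](C)(C)C)=CCC=C(C)C
A6 | alternative 2 | methyl propiolate | COC(=O)C#C
A7 | alternative 3 | (2R,3R)-3-(tert-butyldimethylsilyloxy)-2-[3-geranyl-2,4-bis(methoxymethoxy)-5-(3-methylbut-2-enyl)phenyl]-5,7-dihydroxy-8-(3-methylbut-2-enyl)chroman-4-one | CC(C)=CCC/C(C)=C/Cc1c(OCOC)c(CC=C(C)C)cc([C@H]2Oc3c(CC=C(C)C)c(O)cc(O)c3C(=O)[C@@H]2O[Si](C)(C)C(C)(C)C)c1OCOC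
A8 | alternative 3 | methyl 4-{(2R,3R)-3-(tert-butyldimethylsilyloxy)-2-[3-geranyl-2,4-bis(methoxymethoxy)-5-(3-methylbut-2-enyl)phenyl]-4-oxo-3,4-dihydro-2H-pyran-6-yl}-7-methyl-3-oxooct-6-enoate | CC(C)=CCC/C(C)=C/Cc1c(OCOC)c(CC=C(C)C)cc([C@H]2OC(C(CC=C(C)C)C(=O)CC(=O)OC)=CC(=O)[C@@H]2O[Si](C)(C)C(C)(C)C)c1OCOC
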